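Amounts come first. In the flask, the level asked about is 30.0 mM of starting material lost, and 7.5 mM of free catalyst is charged.

all flasks: free catalyst 7.5 mM

|  | starting material | partner | remark |
|---|---|---|---|
| red | 0.15 M | 0.36 M | run made earlier |
| flask | 0.30 M | 0.360 M |  |

red run (percent of the starting material charged)

| time / min | product / % | starting material / % |
|---|---|---|
| 3.00 | 2.6 | 94.0 |
| 4.00 | 5.2 | 93.5 |
| 6.00 | 4.2 | 91.4 |
| 10.0 | 8.1 | 87.8 |
| 15.0 | 12.3 | 87.7 |
| 25.0 | 14.8 | 81.7 |
| 40.0 | 18.9 | 75.9 |

(each reading ± 1 percentage point)

* factor on the rate of making product when 10% of the starting material are converted if partner is charged twice over
* factor on the rate when 10% of the starting material are converted if free catalyst is charged at 80 mM instead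

- no earlier run changes the charge of free catalyst; that part of a forecast is a guess
- no earlier run changes the charge of partner; that part of a forecast is a guess

The red run suggests that the catalyst takes up starting material in a lump. At its first reading, at 3.00 min, product and starting material together lack 3.40% of the charge. One starting material held per catalyst would be 5.00%, and with a scatter of 1 percentage point on each reading the two may be the same. We therefore read the loss of starting material as having two sources: binding, a pre-steady-state burst, and turnover. Time drops out if we ask how much of the level binding can supply. That ratio is 0.250 in the flask; we call it the burst share, b, the catalyst charge over the starting material lost at the level.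

Now turn the question round. For the rate at the level to grow with the catalyst charge, we expect that the working round must be running by then, with turnover supplying part of the level, so b has to stand below one. The flask meets this. At 80 mM, b is 2.67, more than one, so binding can supply the whole level, and we expect the level to be crossed while catalyst is still binding. With b above one, we commit to a factor under one, less than the 10.7 of plain proportion. No run changes partner, so we have no reckoning for it.

The forecast gives 10 for the catalyst, saying “Rate should therefore scale roughly with catalyst”, and 1.6 for doubled partner. On the catalyst our reckoning differs from it.

The simulation gives 0.0775 at 80 mM of free catalyst, where b is 2.67, and 2.98 for doubled partner.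

2 catalyst intermediate A → spent catalyst (k = 3.70 L mol⁻¹ min⁻¹); catalyst intermediate C → free catalyst + product (k = 7.50 min⁻¹); starting material + free catalyst → catalyst intermediate A (k = 610 L mol⁻¹ min⁻¹); catalyst intermediate A ⇌ catalyst intermediate B (K = 0.150, k = 160 min⁻¹); partner + catalyst intermediate B ⇌ catalyst intermediate C (K = 2.20 L mol⁻¹, k = 4.60 L mol⁻¹ min⁻¹) In the flask, with b at 0.250, the level comes at 0.469 h, and by our reckoning about 75.0% of the loss stands as product then. Meanwhile in the flask the round ran through the catalyst intermediates, and pairs of catalyst intermediate A went to spent catalyst, which held 32.5% of the catalyst at 0.200 h and 82.8% at 2.00 h, when product stood at 16.8% of the starting material charged.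

All runs stem from a simulated flask on assumed constants; noise was put on by code.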